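**Retrosynthetic overview**

1. The target is reached from 5,7-dihydroxy-3,6,8-trimethoxy-2-(4-methoxyphenyl)chromen-4-one by 7-O-benzylation, methylation of the chelated 5-OH and hydrogenolysis.
2. Ring C (O1–C2 and C2–C3 bonds) comes from an Allan–Robinson condensation of a symmetric ω-methoxy acylphloroglucinol with 4-methoxybenzoic anhydride, which also brings in ring B.
3. Ring A comes from a Claisen cyclisation of methyl 2,4,8-trimethoxy-3,5,7-trioxooctanoate, chain C6 adding to ester C1 (the future C4a–C5 bond). The strategy rests on ring A carrying oxygen on C5, C7 and C8a in a phloroglucinol relation, further methoxy groups on C6 and C8, and the C4 acyl carbon on C4a: the pattern that a poly-β-carbonyl chain with methoxy groups on its two inner α-carbons gives on Claisen folding.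
4. The chain is grown from its ester end by three acylations: Claisen self-condensation of methyl methoxyacetate, γ-acetylation of the β-keto ester dianion, and terminal methoxyacetylation of the diketo ester trianion. A methoxymalonate acyl donor is avoided because its acidic C–H would quench a diketone dianion by proton transfer.
5. Order of ring formation: ring A (step 4), then ring C (step 5); ring B is bought.

Key step: step 4

Remark on the chemistry: the open-chain polyketo esters are drawn as keto forms but are mixtures of enol tautomers with labile CH(OMe) centres and are used as such; their enolate salts and the phenoxide salts of later compounds are treated as forms of the numbered compounds and are not numbered separately.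

**Step 1**
Reactants: 1 methyl methoxyacetate (two molecules)
Product: 2 methyl 2,4-dimethoxy-3-oxobutanoate (racemic, C2 labile)
Conditions: NaH (0.55 equiv per ester), THF, 0 °C then reflux; then cold aq. HCl
Reagents that add atoms: none
Why: Claisen self-condensation, in which the sodium enolate of one ester molecule acylates a second and the equilibrium is pulled over by deprotonation of the product at its single acidic C2–H; the new C2 stereocentre is labile and is not controlled.

**Step 2**
Reactants: 2 methyl 2,4-dimethoxy-3-oxobutanoate; 3 N-methoxy-N-methylacetamide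
Product: 4 methyl 2,4-dimethoxy-3,5-dioxohexanoate (enol mixture, C2 and C4 labile)
Conditions: LDA (2.2 equiv, commercial solution), THF, −78 to 0 °C; then 3, −78 °C to rt; cold 1 M HCl
Reagents that add atoms: none
Why: Huckin–Weiler-type γ-acylation of a β-keto ester dianion, where after removal of the C2 proton the second lithiation takes place at the C4 methylene, whose carbanion is the more nucleophilic site, and the Weinreb amide holds the adduct as a lithium chelate until work-up so that the more acidic product cannot quench unreacted dianion; the C4 centre formed is labile.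

**Step 3**
Reactants: 4 methyl 2,4-dimethoxy-3,5-dioxohexanoate; 5 N,2-dimethoxy-N-methylacetamide
Product: 6 methyl 2,4,8-trimethoxy-3,5,7-trioxooctanoate (enol mixture, C2 and C4 labile)
Conditions: LDA (3.3 equiv, commercial solution), THF, −78 to 0 °C; then 5 (1.0 equiv), −78 to 0 °C; cold 1 M HCl to pH 3
Reagents that add atoms: none
Why: Harris-type terminal acylation of a 3,5-diketo ester trianion, where with C2 and C4 already deprotonated the third lithiation can only occur at the C6 methyl group, this last-formed carbanion is the most nucleophilic site, and the Weinreb amide stops the addition at the ketone stage; no fixed stereocentre is formed.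

**Step 4**
Reactants: 6 methyl 2,4,8-trimethoxy-3,5,7-trioxooctanoate
Product: 7 2-methoxy-1-(2,4,6-trihydroxy-3,5-dimethoxyphenyl)ethan-1-one
Conditions: NaOMe (4 equiv), MeOH, argon, 0 to 50 °C; then 1 M HCl
Reagents that add atoms: none
Why: Methoxide deprotonates the chain at its most acidic sites, the C6 methylene between the C5 and C7 ketones and the C4 methine, and the C6 enolate carbon adds to the C1 ester carbonyl, whose neighbour C2 is the least acidic site and so stays largely protonated and keeps the ester electrophilic; loss of methoxide and tautomerisation give the aromatic triol, which leaves all equilibria as its phenoxide. The closest known reaction type is the base-induced Claisen (Dieckmann-type) cyclisation of 3,5,7-triketo esters to acylphloroglucinols, the laboratory counterpart of chalcone-type polyketide folding. Ring A closes in a 6-exo-trig mode (6-enolendo-exo-trig in the enolate sense), forming the future C4a–C5 bond. No stereocentre is created, and the two labile CH(OMe) centres of 6 become sp2 ring carbons. The step needs Claisen over aldol folding: the C2-to-C7 aldol adduct has a quaternary C2 and cannot aromatise, so it can revert, and the C8-to-C3 aldol needs the far less acidic C8 carbanion, which methoxide in methanol does not produce in useful concentration. Because 7 is symmetric about the axis through the acyl-bearing carbon and its para carbon, either ortho hydroxyl can later close ring C to the same flavone.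

**Step 5**
Reactants: 7 2-methoxy-1-(2,4,6-trihydroxy-3,5-dimethoxyphenyl)ethan-1-one; 8 4-methoxybenzoic anhydride
Product: 10 5,7-dihydroxy-3,6,8-trimethoxy-2-(4-methoxyphenyl)-4H-chromen-4-one, via flavone 5,7-bis(4-methoxybenzoate) 9 (not isolated)
Conditions: 8 (6 equiv), 4-MeOC6H4CO2Na (2 equiv), neat, 175–180 °C, N2; then KOH, EtOH–H2O, reflux; then aq. HCl
Reagents that add atoms: none
Why: Allan–Robinson condensation, in which O-aroylation, aroyl transfer to the methylene carbon activated by the ketone, and cyclodehydration of the resulting 1,3-diketone onto an ortho hydroxyl build the pyranone, the symmetry of 7 makes both ortho hydroxyls equivalent so that a single flavone can form, and the alkaline hydrolysis removes the aryl esters on O5 and O7.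

**Step 6**
Reactants: 10 5,7-dihydroxy-3,6,8-trimethoxy-2-(4-methoxyphenyl)-4H-chromen-4-one
Product: 11 7-(benzyloxy)-5-hydroxy-3,6,8-trimethoxy-2-(4-methoxyphenyl)-4H-chromen-4-one
Conditions: BnBr (1.05 equiv), K2CO3 (1.1 equiv), acetone, reflux
Reagents that add atoms: benzyl bromide, BrCc1ccccc1
Why: Williamson ether synthesis made regioselective by acidity, since the 7-OH is a vinylogous acid para to the C4 carbonyl and is ionised by K2CO3 whereas the 5-OH is held in a hydrogen bond to the C4 carbonyl and reacts much more slowly, so one equivalent of benzyl bromide should etherify O7 only.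

**Step 7**
Reactants: 11 7-(benzyloxy)-5-hydroxy-3,6,8-trimethoxy-2-(4-methoxyphenyl)-4H-chromen-4-one
Product: 12 7-(benzyloxy)-3,5,6,8-tetramethoxy-2-(4-methoxyphenyl)-4H-chromen-4-one
Conditions: MeI (5 equiv), K2CO3 (3 equiv), DMF, 50 °C
Reagents that add atoms: methyl iodide, CI
Why: Williamson methylation of the chelated peri 5-OH, the only remaining acidic group, which needs excess methyl iodide and warming but meets no competing nucleophile.

**Step 8**
Reactants: 12 7-(benzyloxy)-3,5,6,8-tetramethoxy-2-(4-methoxyphenyl)-4H-chromen-4-one
Product: 13 7-hydroxy-3,5,6,8-tetramethoxy-2-(4-methoxyphenyl)-4H-chromen-4-one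
Conditions: H2 (1 atm), 10% Pd/C, EtOAc–MeOH, rt
Reagents that add atoms: none
Why: Catalytic hydrogenolysis of the benzyl aryl ether; the aryl methyl ethers and the tetrasubstituted C2=C3 bond of the pyranone should not be reduced at 1 atm and room temperature.

**Compound list**

1 | methyl methoxyacetate | COCC(=O)OC | starting material
2 | methyl 2,4-dimethoxy-3-oxobutanoate (racemic, labile) | COCC(=O)C(OC)C(=O)OC | intermediate
3 | N-methoxy-N-methylacetamide | CC(=O)N(C)OC | starting material
4 | methyl 2,4-dimethoxy-3,5-dioxohexanoate (tautomer mixture, stereocentres labile) | CC(=O)C(OC)C(=O)C(OC)C(=O)OC | intermediate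
5 | N,2-dimethoxy-N-methylacetamide | COCC(=O)N(C)OC | starting material
6 | methyl 2,4,8-trimethoxy-3,5,7-trioxooctanoate (tautomer mixture, stereocentres labile) | COCC(=O)CC(=O)C(OC)C(=O)C(OC)C(=O)OC | intermediate
7 | 2-methoxy-1-(2,4,6-trihydroxy-3,5-dimethoxyphenyl)ethan-1-one | COCC(=O)c1c(O)c(OC)c(O)c(OC)c1O | intermediate
8 | 4-methoxybenzoic anhydride | COc1ccc(C(=O)OC(=O)c2ccc(OC)cc2)cc1 | starting material
9 | 3,6,8-trimethoxy-2-(4-methoxyphenyl)-4-oxo-4H-chromene-5,7-diyl bis(4-methoxybenzoate) | COc1ccc(-c2oc3c(OC)c(OC(=O)c4ccc(OC)cc4)c(OC)c(OC(=O)c4ccc(OC)cc4)c3c(=O)c2OC)cc1 | intermediate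
10 | 5,7-dihydroxy-3,6,8-trimethoxy-2-(4-methoxyphenyl)-4H-chromen-4-one | COc1ccc(-c2oc3c(OC)c(O)c(OC)c(O)c3c(=O)c2OC)cc1 | intermediate
11 | 7-(benzyloxy)-5-hydroxy-3,6,8-trimethoxy-2-(4-methoxyphenyl)-4H-chromen-4-one | COc1ccc(-c2oc3c(OC)c(OCc4ccccc4)c(OC)c(O)c3c(=O)c2OC)cc1 | intermediate
12 | 7-(benzyloxy)-3,5,6,8-tetramethoxy-2-(4-methoxyphenyl)-4H-chromen-4-one | COc1ccc(-c2oc3c(OC)c(OCc4ccccc4)c(OC)c(OC)c3c(=O)c2OC)cc1 | intermediate
13 | 7-hydroxy-3,5,6,8-tetramethoxy-2-(4-methoxyphenyl)-4H-chromen-4-one | COc1ccc(-c2oc3c(OC)c(O)c(OC)c(OC)c3c(=O)c2OC)cc1 | target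

**Total step count:** 8. **Longest linear sequence:** 8 steps (1 → 2 → 4 → 6 → 7 → 10 → 11 → 12 → 13).

**Steps most likely to fail**

Step 4. The chain may fold by the aldol mode (C2 onto C7, followed by dehydration to a non-aromatic ring) or be cut by retro-Claisen attack of methoxide, faster than the C6-to-C1 closure. The fallback takes ring A from an arene and forms the ring–acyl bond by aryllithium acylation; it sets out from compound 5 and comes back at compound 7. Commercial 1,3,5-tris(benzyloxy)benzene is dibrominated (NBS, 2 equiv, MeCN, 0 °C) to 1,3,5-tris(benzyloxy)-2,4-dibromobenzene F1. Ullmann-type methoxylation (NaOMe, CuBr, DMF–MeOH, 110 °C) then gives 1,3,5-tris(benzyloxy)-2,4-dimethoxybenzene F2. Bromination of the last free ring position (NBS, MeCN) gives 1,3,5-tris(benzyloxy)-2-bromo-4,6-dimethoxybenzene F3. Bromine–lithium exchange (n-BuLi, THF, −78 °C) and addition to Weinreb amide 5 should give 1-[2,4,6-tris(benzyloxy)-3,5-dimethoxyphenyl]-2-methoxyethan-1-one F4. Hydrogenolysis (H2, Pd/C, EtOAc) frees the three phenols and gives 7.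

Step 3. The third deprotonation may stay incomplete, or the trianion may take a proton from the α-methylene of the amide instead of adding to it, returning 4. The fallback moves the disconnection to the C4–C5 bond so that only a dianion is needed; it sets out from compound 2 and comes back at compound 6. Commercial methyl 4-methoxy-3-oxobutanoate is ketalised (ethylene glycol, TsOH, toluene, water removal) to methyl 2-[2-(methoxymethyl)-1,3-dioxolan-2-yl]acetate F5. The dianion of 2 (LDA, 2 equiv of dianion per ester, THF, −78 to 0 °C) is acylated at C4 by this ester to give methyl 2,4-dimethoxy-6-[2-(methoxymethyl)-1,3-dioxolan-2-yl]-3,5-dioxohexanoate F6. Brief mild deketalisation (1 M HCl, THF, rt) should give 6.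

Step 5. In the melt at 180 °C the electron-rich triol may decompose or oxidise before the hindered α-methoxy methylene is C-aroylated. The fallback is the stepwise Baker–Venkataraman sequence under mild conditions; it sets out from compound 7 and comes back at compound 10. Compound 7 is tris-aroylated with 8 (Et3N, DMAP, CH2Cl2, rt) to 2-(2-methoxyacetyl)-4,6-dimethoxybenzene-1,3,5-triyl tris(4-methoxybenzoate) F7. Base-induced aroyl migration (LiHMDS, THF, −78 °C to rt) gives the 1,3-diketone 5-hydroxy-2,6-dimethoxy-4-[2-methoxy-3-(4-methoxyphenyl)-3-oxopropanoyl]-1,3-phenylene bis(4-methoxybenzoate) F8. Acid cyclodehydration (catalytic H2SO4, AcOH, 90 °C) gives diester 9, which is hydrolysed with KOH in aqueous ethanol to 10.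

**Further compounds**

F1 | step 4 | 1,3,5-tris(benzyloxy)-2,4-dibromobenzene | Brc1c(OCc2ccccc2)cc(OCc2ccccc2)c(Br)c1OCc1ccccc1
F2 | step 4 | 1,3,5-tris(benzyloxy)-2,4-dimethoxybenzene | COc1c(OCc2ccccc2)cc(OCc2ccccc2)c(OC)c1OCc1ccccc1
F3 | step 4 | 1,3,5-tris(benzyloxy)-2-bromo-4,6-dimethoxybenzene | COc1c(OCc2ccccc2)c(Br)c(OCc2ccccc2)c(OC)c1OCc1ccccc1
F4 | step 4 | 1-[2,4,6-tris(benzyloxy)-3,5-dimethoxyphenyl]-2-methoxyethan-1-one | COCC(=O)c1c(OCc2ccccc2)c(OC)c(OCc2ccccc2)c(OC)c1OCc1ccccc1
F5 | step 3 | methyl 2-[2-(methoxymethyl)-1,3-dioxolan-2-yl]acetate | COCC1(CC(=O)OC)OCCO1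
F6 | step 3 | methyl 2,4-dimethoxy-6-[2-(methoxymethyl)-1,3-dioxolan-2-yl]-3,5-dioxohexanoate | COCC1(CC(=O)C(OC)C(=O)C(OC)C(=O)OC)OCCO1
F7 | step 5 | 2-(2-methoxyacetyl)-4,6-dimethoxybenzene-1,3,5-triyl tris(4-methoxybenzoate) | COCC(=O)c1c(OC(=O)c2ccc(OC)cc2)c(OC)c(OC(=O)c2ccc(OC)cc2)c(OC)c1OC(=O)c1ccc(OC)cc1
F8 | step 5 | 5-hydroxy-2,6-dimethoxy-4-[2-methoxy-3-(4-methoxyphenyl)-3-oxopropanoyl]-1,3-phenylene bis(4-methoxybenzoate) | COC(C(=O)c1ccc(OC)cc1)C(=O)c1c(O)c(OC)c(OC(=O)c2ccc(OC)cc2)c(OC)c1OC(=O)c1ccc(OC)cc1
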